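**Plan**

- Labdane numbering is used: ring A = C1–C5 and C10 (C3 carbinol, C4 gem-dimethyl); ring B = C5–C10 (C7=C8 alkene, methyl on C8, side chain on C9, methyl C20 on C10); chain C11–C15 with the ester oxygen on C15.
- Retrosynthesis: cut the C15–O ester bond; cut the ring B bond C9–C10, tracing the C7=C8 alkene back to an E C8=C9 alkene with a phenylsulfonyl group on C7, and the C10 methyl back to an exocyclic C10=C20 methylene; cut C6–C7 (sulfone alkylation) into a ring A triflate and a geraniol-derived ten-carbon allyl sulfone.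
- Forward: ring A arises first (titanocene radical cyclization of (R)-6,7-epoxygeranyl acetate), the C7–C15 chain is joined at C6, ring B is closed last (C9–C10), then C3 reduction, desilylation and esterification.
- Enabling feature: C10 is a quaternary ring A carbon whose methyl can be written as =CH2, so hydrogen-atom transfer gives a tertiary C10 radical; C9 lies six atoms away through C5–C6–C7–C8; C7 is allylic to C8=C9, so a sulfonyl group there leaves as a radical after ring closure and fixes the alkene at C7=C8.
- Stereochemistry: C5 from the Shi epoxide through the chair radical cyclization; C10 and C9 from C5 through the chair transition state of the ring B closure; C3 (axial, S, cis to H-5) from L-Selectride reduction of the 3-ketone; the ester centre from (S)-3-methylpentanoic acid; both E alkenes from geraniol and geranyl acetate.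

Key step: step 9

Remark: (S)-3-methylpentanoic acid (17) is taken as a purchasable chiral-pool acid, and 13 is carried as both epimers at the sulfonyl-bearing carbon because step 9 destroys that centre.

**Route**

Step 1
Reactants: 1 geranyl acetate
Product: 2 (2E)-5-[(2R)-3,3-dimethyloxiran-2-yl]-3-methylpent-2-en-1-yl acetate ((R)-6,7-epoxygeranyl acetate)
Conditions: D-fructose-derived Shi ketone (1,2:4,5-di-O-isopropylidene-β-D-erythro-2,3-hexodiulo-2,6-pyranose, 30 mol%), KHSO5 (as Oxone), K2CO3, Bu4NHSO4 (cat.), MeCN–CH2(OMe)2/aq. Na2B4O7–Na2EDTA buffer, 0 °C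
Reagents that add atoms: potassium peroxymonosulfate, [K+].[O-]S(=O)(=O)OO
Why: Shi asymmetric epoxidation, in which the chiral dioxirane should attack only the electron-richer 6,7-alkene (the 2,3-alkene is deactivated by the allylic acetate) through the spiro transition state that gives the (R)-epoxide, the centre that later fixes C5.

Step 2
Reactants: 2 (R)-6,7-epoxygeranyl acetate
Product: 3 [(1S,3R)-3-hydroxy-2,2-dimethyl-6-methylidenecyclohexyl]methyl acetate
Conditions: Cp2TiCl2 (2.2 equiv), Mn dust (8 equiv), THF, rt, slow addition of 2; then 1 M HCl work-up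
Reagents that add atoms: none
Why: Nugent–RajanBabu-type reductive epoxide opening by Cp2TiCl (trivalent titanium) gives the tertiary radical, which should close ring A 6-endo through a chair transition state with the titanium alkoxide equatorial (setting the CH2OAc-bearing carbon cis to the retained C–O centre) before trapping by a further Cp2TiCl and β-hydride loss to the exocyclic alkene.

Step 3
Reactants: 3 [(1S,3R)-3-hydroxy-2,2-dimethyl-6-methylidenecyclohexyl]methyl acetate
Product: 4 [(1S)-2,2-dimethyl-6-methylidene-3-oxocyclohexyl]methyl acetate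
Conditions: Dess–Martin periodinane (1.3 equiv), CH2Cl2, 0 °C to rt
Reagents that add atoms: none
Why: Dess–Martin oxidation of the secondary alcohol leaves acetate and exocyclic alkene untouched and removes the equatorial C3 carbinol centre, whose task was to set C5 and which is re-made with the opposite sense in step 10.

Step 4
Reactants: 4 [(1S)-2,2-dimethyl-6-methylidene-3-oxocyclohexyl]methyl acetate
Product: 5 (3S)-3-(hydroxymethyl)-2,2-dimethyl-4-methylidenecyclohexan-1-one
Conditions: K2CO3 (0.2 equiv), MeOH, 0 °C
Reagents that add atoms: none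
Why: Base-catalysed transesterification (Zemplén-type methanolysis) frees the primary alcohol, and the stereocentre cannot epimerise because it is separated from the carbonyl by the quaternary carbon.

Step 5
Reactants: 6 geraniol
Product: 7 tert-butyl{[(2E)-3,7-dimethylocta-2,6-dien-1-yl]oxy}dimethylsilane
Conditions: TBSCl, imidazole, CH2Cl2, 0 °C to rt
Reagents that add atoms: tert-butyldimethylsilyl chloride, CC(C)(C)[Si](C)(C)Cl
Why: Standard silylation of a primary allylic alcohol gives an ether that tolerates the later organolithium, radical and hydride steps.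

Step 6
Reactants: 7 tert-butyl{[(2E)-3,7-dimethylocta-2,6-dien-1-yl]oxy}dimethylsilane
Product: 8 (2E,6E)-8-{[tert-butyl(dimethyl)silyl]oxy}-2,6-dimethylocta-2,6-dien-1-ol
Conditions: SeO2 (0.1 equiv), t-BuOOH (70% aq., 2.5 equiv), salicylic acid (0.1 equiv), CH2Cl2, rt
Reagents that add atoms: tert-butyl hydroperoxide, CC(C)(C)OO
Why: Riley allylic oxidation (ene reaction then [2,3]-sigmatropic shift) should oxidise the E methyl group of the terminal trisubstituted alkene, the 2,3-alkene being deactivated by the allylic silyloxy group, and give the E allylic alcohol.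

Step 7
Reactants: 8 (2E,6E)-8-{[tert-butyl(dimethyl)silyl]oxy}-2,6-dimethylocta-2,6-dien-1-ol
Product: 10 tert-butyl{[(2E,6E)-3,7-dimethyl-8-(phenylsulfonyl)octa-2,6-dien-1-yl]oxy}dimethylsilane, via allylic bromide 9 (not isolated)
Conditions: CBr4, PPh3, CH2Cl2, −20 °C; then PhSO2Na, DMF, rt
Reagents that add atoms: sodium benzenesulfinate, [Na+].[O-]S(=O)c1ccccc1
Why: Appel bromination followed by SN2 S-alkylation of the sulfinate in DMF should give the primary E allyl sulfone without allylic transposition.

Step 8
Reactants: 5 (3S)-3-(hydroxymethyl)-2,2-dimethyl-4-methylidenecyclohexan-1-one; 10 tert-butyl{[(2E,6E)-3,7-dimethyl-8-(phenylsulfonyl)octa-2,6-dien-1-yl]oxy}dimethylsilane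
Product: 13 (3S)-3-[(3E,7E)-9-{[tert-butyl(dimethyl)silyl]oxy}-3,7-dimethyl-2-(phenylsulfonyl)nona-3,7-dien-1-yl]-2,2-dimethyl-4-methylidenecyclohexan-1-one (both epimers at the sulfonyl carbon), via keto triflate 11 (not isolated), via lithiated sulfone 12 (not isolated)
Conditions: 5, Tf2O, 2,6-lutidine, CH2Cl2, −78 °C (11, used crude, 1.2 equiv); 10, n-BuLi, THF–DMPU, −78 °C (12); 11 added to 12, −78 to −40 °C
Reagents that add atoms: none
Why: Julia-type sulfone coupling, in which the α-carbon of the lithiated allyl sulfone is alkylated by the primary triflate at low temperature to form the C6–C7 bond with the E alkene retained, while addition of the soft carbanion to the hindered α,α-dimethyl ketone is reversible and the new sulfonyl-bearing centre needs no control.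

Step 9
Reactants: 13 (3S)-3-[(3E,7E)-9-{[tert-butyl(dimethyl)silyl]oxy}-3,7-dimethyl-2-(phenylsulfonyl)nona-3,7-dien-1-yl]-2,2-dimethyl-4-methylidenecyclohexan-1-one
Product: 14 (4aS,5R,8aS)-5-[(3E)-5-{[tert-butyl(dimethyl)silyl]oxy}-3-methylpent-3-en-1-yl]-1,1,4a,6-tetramethyl-3,4,4a,5,8,8a-hexahydronaphthalen-2(1H)-one
Conditions: Fe(acac)3 (30 mol%), PhSiH3 (2.5 equiv), EtOH, 60 °C, argon
Reagents that add atoms: none
Why: Proposed new method: the iron hydride formed from Fe(acac)3 and PhSiH3 should transfer a hydrogen atom to the terminal CH2 of the ring A methylene to give the tertiary C10 radical, which adds to C9 of the E allyl sulfone, and the resulting tertiary C8 radical expels PhSO2• by β-scission of the C7–S bond, so that the alkene appears at C7=C8 and divalent iron is returned to the trivalent state by reducing PhSO2• to sulfinate. The closest known reaction types are the hydrogen-atom-transfer-initiated reductive olefin coupling with Fe(acac)3 and PhSiH3 (Mukaiyama-type radical hydrofunctionalization, tertiary radicals adding to acceptor alkenes to form quaternary carbons) and the radical allylation of alkyl radicals by allyl sulfones through addition and fragmentation, and what is new is their union in an endo ring closure on an unactivated allyl sulfone. Ring B closes in the 6-endo-trig mode, the 5-exo mode being disfavoured because it would need attack at the fully substituted C8. C10 and C9 are controlled by the C5 stereocentre through a chair-like transition state in which the C5–C6 tether is equatorial on ring A, the new C9–C10 bond forms equatorially (C20 axial and trans to H-5) and the E geometry of C8=C9 places the C9 side chain equatorial, as in the second ring closure of radical polyene cyclizations. The step needs chemoselective hydrogen-atom transfer, secured by the 1,1-disubstituted ring A alkene against two trisubstituted and allylically deactivated chain alkenes, and a single alkene position, secured by the sulfonyl leaving group on C7, both C7 epimers converging.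

Step 10
Reactants: 14 (4aS,5R,8aS)-5-[(3E)-5-{[tert-butyl(dimethyl)silyl]oxy}-3-methylpent-3-en-1-yl]-1,1,4a,6-tetramethyl-3,4,4a,5,8,8a-hexahydronaphthalen-2(1H)-one
Product: 15 (2S,4aS,5R,8aS)-5-[(3E)-5-{[tert-butyl(dimethyl)silyl]oxy}-3-methylpent-3-en-1-yl]-1,1,4a,6-tetramethyl-1,2,3,4,4a,5,8,8a-octahydronaphthalen-2-ol
Conditions: LiBH(s-Bu)3 (L-Selectride, 1.5 equiv), THF, −78 °C; aqueous work-up
Reagents that add atoms: none
Why: Steric approach control in the rigid trans-decalin, where the bulky trialkylborohydride should add from the equatorial direction to avoid the syn-axial hydrogens on C1 and C5 and give the axial (S) alcohol cis to H-5, as known for 4,4-dimethyl-3-keto terpenoids.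

Step 11
Reactants: 15 (2S,4aS,5R,8aS)-5-[(3E)-5-{[tert-butyl(dimethyl)silyl]oxy}-3-methylpent-3-en-1-yl]-1,1,4a,6-tetramethyl-1,2,3,4,4a,5,8,8a-octahydronaphthalen-2-ol
Product: 16 (2S,4aS,5R,8aS)-5-[(3E)-5-hydroxy-3-methylpent-3-en-1-yl]-1,1,4a,6-tetramethyl-1,2,3,4,4a,5,8,8a-octahydronaphthalen-2-ol
Conditions: Bu4NF, THF, 0 °C to rt
Reagents that add atoms: none
Why: Fluoride-mediated cleavage of the primary allylic silyl ether should proceed without touching the alkenes or the secondary alcohol.

Step 12
Reactants: 16 (2S,4aS,5R,8aS)-5-[(3E)-5-hydroxy-3-methylpent-3-en-1-yl]-1,1,4a,6-tetramethyl-1,2,3,4,4a,5,8,8a-octahydronaphthalen-2-ol; 17 (S)-3-methylpentanoic acid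
Product: 18 (2E)-5-[(1R,4aS,6S,8aS)-6-hydroxy-2,5,5,8a-tetramethyl-1,4,4a,5,6,7,8,8a-octahydronaphthalen-1-yl]-3-methylpent-2-en-1-yl (3S)-3-methylpentanoate
Conditions: EDC·HCl (1.2 equiv), DMAP (0.1 equiv), 17 (1.05 equiv), CH2Cl2, 0 °C
Reagents that add atoms: none
Why: Steglich esterification should acylate the unhindered primary allylic alcohol far faster than the axial C3–OH flanked by the gem-dimethyl carbon, and the acid stereocentre, β to the carboxyl, cannot epimerise.

**Compound list**

1 | geranyl acetate | CC(=O)OC/C=C(\C)CCC=C(C)C | starting material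
2 | (2E)-5-[(2R)-3,3-dimethyloxiran-2-yl]-3-methylpent-2-en-1-yl acetate | CC(=O)OC/C=C(\C)CC[C@H]1OC1(C)C | intermediate
3 | [(1S,3R)-3-hydroxy-2,2-dimethyl-6-methylidenecyclohexyl]methyl acetate | CC(=O)OC[C@@H]1C(C)(C)[C@H](O)CCC1=C | intermediate
4 | [(1S)-2,2-dimethyl-6-methylidene-3-oxocyclohexyl]methyl acetate | CC(=O)OC[C@@H]1C(C)(C)C(=O)CCC1=C | intermediate
5 | (3S)-3-(hydroxymethyl)-2,2-dimethyl-4-methylidenecyclohexan-1-one | OC[C@@H]1C(C)(C)C(=O)CCC1=C | intermediate
6 | geraniol | OC/C=C(\C)CCC=C(C)C | starting material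
7 | tert-butyl{[(2E)-3,7-dimethylocta-2,6-dien-1-yl]oxy}dimethylsilane | CC(C)(C)[Si](C)(C)OC/C=C(\C)CCC=C(C)C | intermediate
8 | (2E,6E)-8-{[tert-butyl(dimethyl)silyl]oxy}-2,6-dimethylocta-2,6-dien-1-ol | CC(C)(C)[Si](C)(C)OC/C=C(\C)CC/C=C(\C)CO | intermediate
9 | {[(2E,6E)-8-bromo-3,7-dimethylocta-2,6-dien-1-yl]oxy}(tert-butyl)dimethylsilane | CC(C)(C)[Si](C)(C)OC/C=C(\C)CC/C=C(\C)CBr | intermediate
10 | tert-butyl{[(2E,6E)-3,7-dimethyl-8-(phenylsulfonyl)octa-2,6-dien-1-yl]oxy}dimethylsilane | CC(C)(C)[Si](C)(C)OC/C=C(\C)CC/C=C(\C)CS(=O)(=O)c1ccccc1 | intermediate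
11 | [(1S)-2,2-dimethyl-6-methylidene-3-oxocyclohexyl]methyl trifluoromethanesulfonate | O=S(=O)(OC[C@@H]1C(C)(C)C(=O)CCC1=C)C(F)(F)F | intermediate
12 | α-lithio derivative of sulfone 10 (lithium on the sulfonyl-bearing carbon) | CC(C)(C)[Si](C)(C)OC/C=C(\C)CC/C=C(\C)C([Li])S(=O)(=O)c1ccccc1 | intermediate
13 | (3S)-3-[(3E,7E)-9-{[tert-butyl(dimethyl)silyl]oxy}-3,7-dimethyl-2-(phenylsulfonyl)nona-3,7-dien-1-yl]-2,2-dimethyl-4-methylidenecyclohexan-1-one, both epimers at the sulfonyl carbon | CC(C)(C)[Si](C)(C)OC/C=C(\C)CC/C=C(\C)C(C[C@@H]1C(C)(C)C(=O)CCC1=C)S(=O)(=O)c1ccccc1 | intermediate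
14 | (4aS,5R,8aS)-5-[(3E)-5-{[tert-butyl(dimethyl)silyl]oxy}-3-methylpent-3-en-1-yl]-1,1,4a,6-tetramethyl-3,4,4a,5,8,8a-hexahydronaphthalen-2(1H)-one | CC(C)(C)[Si](C)(C)OC/C=C(\C)CC[C@@H]1C(C)=CC[C@@H]2C(C)(C)C(=O)CC[C@@]12C | intermediate
15 | (2S,4aS,5R,8aS)-5-[(3E)-5-{[tert-butyl(dimethyl)silyl]oxy}-3-methylpent-3-en-1-yl]-1,1,4a,6-tetramethyl-1,2,3,4,4a,5,8,8a-octahydronaphthalen-2-ol | CC(C)(C)[Si](C)(C)OC/C=C(\C)CC[C@@H]1C(C)=CC[C@@H]2C(C)(C)[C@@H](O)CC[C@@]12C | intermediate
16 | (2S,4aS,5R,8aS)-5-[(3E)-5-hydroxy-3-methylpent-3-en-1-yl]-1,1,4a,6-tetramethyl-1,2,3,4,4a,5,8,8a-octahydronaphthalen-2-ol | OC/C=C(\C)CC[C@@H]1C(C)=CC[C@@H]2C(C)(C)[C@@H](O)CC[C@@]12C | intermediate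
17 | (S)-3-methylpentanoic acid | CC[C@H](C)CC(=O)O | starting material
18 | (2E)-5-[(1R,4aS,6S,8aS)-6-hydroxy-2,5,5,8a-tetramethyl-1,4,4a,5,6,7,8,8a-octahydronaphthalen-1-yl]-3-methylpent-2-en-1-yl (3S)-3-methylpentanoate | CC[C@H](C)CC(=O)OC/C=C(\C)CC[C@@H]1C(C)=CC[C@@H]2C(C)(C)[C@@H](O)CC[C@@]12C | target

**Count**

Total steps: 12. Longest linear sequence: 9 steps (steps 1, 2, 3, 4, 8, 9, 10, 11, 12).

**Steps most likely to fail**

Step 9 (carries the new-method label). The tertiary C10 radical may be reduced before it cyclizes. Fragmentation may be slow when the C7–S bond lies in the nodal plane of the C8 radical. Liberated sulfonyl radicals may start chains of their own, and hydrogen-atom transfer may stray to the chain alkenes. Fallback with known chemistry, setting out from 13: the sulfonyl-radical chain cyclization of dienyl allyl sulfones (catalytic benzenesulfinic acid and dilauroyl peroxide, benzene, 80 °C). Here PhSO2• adds to the exocyclic CH2, the same C10 radical closes ring B 6-endo on C9 and expels PhSO2• from C7. This should give (4aR,5R,8aR)-5-[(3E)-5-{[tert-butyl(dimethyl)silyl]oxy}-3-methylpent-3-en-1-yl]-1,1,6-trimethyl-4a-[(phenylsulfonyl)methyl]-3,4,4a,5,8,8a-hexahydronaphthalen-2(1H)-one F1. Reductive desulfonylation of this primary sulfone (Na(Hg), Na2HPO4, MeOH–THF, −20 to 0 °C) then comes back to the route at 14.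

Step 8. The sulfonyl carbanion may add to or enolise the C3 ketone, and the hindered primary triflate may eliminate or decompose before C-alkylation. Fallback setting out from 3, with the ketone absent during the coupling and a stable iodide as electrophile. Methanolysis (K2CO3, MeOH) gives (1R,3S)-3-(hydroxymethyl)-2,2-dimethyl-4-methylidenecyclohexan-1-ol F2. Selective Appel iodination of the primary hydroxyl (I2, PPh3, imidazole, CH2Cl2) gives (1R,3S)-3-(iodomethyl)-2,2-dimethyl-4-methylidenecyclohexan-1-ol F3. Alkylation with 12 (2.2 equiv, made from 10 as in step 8; THF–DMPU, −78 °C to rt) gives (1R,3S)-3-[(3E,7E)-9-{[tert-butyl(dimethyl)silyl]oxy}-3,7-dimethyl-2-(phenylsulfonyl)nona-3,7-dien-1-yl]-2,2-dimethyl-4-methylidenecyclohexan-1-ol F4. Dess–Martin oxidation of F4 comes back to the route at 13.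

Step 2. The radical cyclization may lose material by premature reduction of the tertiary radical before ring closure and by non-selective hydride loss on termination. Fallback setting out from 2: switch from the radical to the polar manifold, an epoxide-initiated cation–olefin cyclization with ZrCl4 in CH2Cl2 at low temperature. The same chair transition state should give the same cis relation, and proton loss should give the alkene. After separation of double-bond isomers it comes back to the route at 3 and makes no compound outside the list (F0).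

**Further compounds**

F1 | step 9 | (4aR,5R,8aR)-5-[(3E)-5-{[tert-butyl(dimethyl)silyl]oxy}-3-methylpent-3-en-1-yl]-1,1,6-trimethyl-4a-[(phenylsulfonyl)methyl]-3,4,4a,5,8,8a-hexahydronaphthalen-2(1H)-one | CC(C)(C)[Si](C)(C)OC/C=C(\C)CC[C@@H]1C(C)=CC[C@@H]2C(C)(C)C(=O)CC[C@@]12CS(=O)(=O)c1ccccc1
F2 | step 8 | (1R,3S)-3-(hydroxymethyl)-2,2-dimethyl-4-methylidenecyclohexan-1-ol | OC[C@@H]1C(C)(C)[C@H](O)CCC1=C
F3 | step 8 | (1R,3S)-3-(iodomethyl)-2,2-dimethyl-4-methylidenecyclohexan-1-ol | IC[C@@H]1C(C)(C)[C@H](O)CCC1=C
F4 | step 8 | (1R,3S)-3-[(3E,7E)-9-{[tert-butyl(dimethyl)silyl]oxy}-3,7-dimethyl-2-(phenylsulfonyl)nona-3,7-dien-1-yl]-2,2-dimethyl-4-methylidenecyclohexan-1-ol, both epimers at the sulfonyl carbon | CC(C)(C)[Si](C)(C)OC/C=C(\C)CC/C=C(\C)C(C[C@@H]1C(C)(C)[C@H](O)CCC1=C)S(=O)(=O)c1ccccc1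
F0 | step 2 | none | none
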